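**Retrosynthetic overview**
1. Target 43 ⇒ macrolide alkyne 34 + dienyl iodide 41 (C23–C24 bond). The (22E,24Z,26Z)-triene with its doubly allylic C28 is prone to thermal [1,7]-H shift, so it is attached last, at or below room temperature.
2. 34 ⇒ β-keto lactone 32 ⇒ seco-dioxinone 30. The only ring (22-membered lactone) is closed at C1–O21 by intramolecular capture of an acylketene by the C21 hydroxyl, mirroring thioesterase off-loading of a β-keto acyl chain. The ketoreduction is deferred: C5-OH-directed 1,3-anti reduction sets C3 after ring closure.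
3. 30 ⇒ enal 23 + dienol ether 26 (C4–C5, vinylogous Mukaiyama aldol sets C5); 23 ⇒ sulfone 14 + aldehyde 20 (C14=C15, Julia–Kocienski).
4. 20 ⇒ alkyne 18 (C11 from epoxide 15) + acetal 19 (C8–C9, Ru Alder-ene builds the 1,4-diene); 14 ⇒ Marshall propargylation (C20–C21 anti), then alkenylzinc addition to aldehyde 9 (C17–C18).
5. Ring order: one ring only, formed in step 17; 41 comes from but-2-yn-1-ol by hydroalumination–iodination, oxidation and Z-selective Wittig reaction.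

Assumption: (S)-but-3-yn-2-ol (1) and (S)-2-(but-3-en-1-yl)oxirane (15) are bought as single enantiomers; labels C1–C30 run along the target chain from the lactone carbonyl (C1) to the terminal vinyl carbon (C30).

Step 1
Reactants: 1 (S)-but-3-yn-2-ol
Product: 2 (S)-but-3-yn-2-yl methanesulfonate
Conditions: MsCl, Et3N, CH2Cl2, −78 to 0 °C
Reagents that add atoms: methanesulfonyl chloride, CS(=O)(=O)Cl
Why: O-sulfonylation leaves the C–O stereocentre untouched and provides the leaving group for the Marshall propargylation.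

Step 2
Reactants: 2 (S)-but-3-yn-2-yl methanesulfonate; 3 3-(trimethylsilyl)prop-2-ynal
Product: 5 (3R,4R)-4-methyl-1-(trimethylsilyl)hexa-1,5-diyn-3-ol, via allenyl(ethyl)zinc 4 (not isolated)
Conditions: Pd(OAc)2 (5 mol%), PPh3 (5 mol%), Et2Zn (3 equiv), THF, −78 to −20 °C
Reagents that add atoms: none
Why: Marshall propargylation: zerovalent palladium formed in situ attacks the mesylate anti-SN2', zinc exchange gives (M)-allenylzinc 4, and its closed syn-SE2' transition state with the ynal gives the anti-homopropargylic alcohol, fixing C20 (R, net inversion of the mesylate carbon) and C21 together.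

Step 3
Reactants: 5 (3R,4R)-4-methyl-1-(trimethylsilyl)hexa-1,5-diyn-3-ol
Product: 6 triethyl{[(3R,4R)-4-methyl-1-(trimethylsilyl)hexa-1,5-diyn-3-yl]oxy}silane
Conditions: Et3SiCl, imidazole, DMF, 0 °C
Reagents that add atoms: chlorotriethylsilane, CC[Si](Cl)(CC)CC
Why: Silyl ether formation masks the C21 hydroxyl with the one silyl group that can later be removed in the presence of tert-butyldimethylsilyl ethers.

Step 4
Reactants: 7 prop-2-enal; 8 1-phenyl-1H-tetrazole-5-thiol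
Product: 9 3-[(1-phenyl-1H-tetrazol-5-yl)sulfanyl]propanal
Conditions: Et3N (5 mol%), CH2Cl2, 0 °C, used fresh
Reagents that add atoms: none
Why: Base-catalysed thia-Michael addition at 0 °C gives the kinetic S-adduct, which carries the C17 aldehyde and the latent Julia–Kocienski sulfone.

Step 5
Reactants: 6 triethyl{[(3R,4R)-4-methyl-1-(trimethylsilyl)hexa-1,5-diyn-3-yl]oxy}silane; 9 3-[(1-phenyl-1H-tetrazol-5-yl)sulfanyl]propanal
Product: 12 (3S,4E,6R,7R)-6-methyl-1-[(1-phenyl-1H-tetrazol-5-yl)sulfanyl]-7-[(triethylsilyl)oxy]-9-(trimethylsilyl)non-4-en-8-yn-3-ol, via alkenylborane 10 (not isolated), via alkenylzinc 11 (not isolated)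
Conditions: Cy2BH, PhMe, 0 °C to rt; Me2Zn, −78 °C; (+)-MIB [(2R)-3-exo-morpholinoisoborneol, 10 mol%]; then 9, −20 to 0 °C
Reagents that add atoms: none
Why: Oppolzer–Walsh alkenylation: syn hydroboration of the terminal alkyne gives E-alkenylborane 10 (the silylated alkyne is inert), boron–zinc exchange gives 11, and the (+)-MIB zinc catalyst delivers it to the Re face of aldehyde 9, setting C17 (S) and the E C18=C19 alkene in one operation.

Step 6
Reactants: 12 (3S,4E,6R,7R)-6-methyl-1-[(1-phenyl-1H-tetrazol-5-yl)sulfanyl]-7-[(triethylsilyl)oxy]-9-(trimethylsilyl)non-4-en-8-yn-3-ol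
Product: 13 5-{[(3S,4E,6R,7R)-3-[(tert-butyldimethylsilyl)oxy]-6-methyl-7-[(triethylsilyl)oxy]-9-(trimethylsilyl)non-4-en-8-yn-1-yl]sulfanyl}-1-phenyl-1H-tetrazole
Conditions: t-BuMe2SiCl, imidazole, DMF, rt
Reagents that add atoms: tert-butylchlorodimethylsilane, CC(C)(C)[Si](C)(C)Cl
Why: Silyl ether formation protects the C17 allylic alcohol before carbanion chemistry.

Step 7
Reactants: 13 5-{[(3S,4E,6R,7R)-3-[(tert-butyldimethylsilyl)oxy]-6-methyl-7-[(triethylsilyl)oxy]-9-(trimethylsilyl)non-4-en-8-yn-1-yl]sulfanyl}-1-phenyl-1H-tetrazole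
Product: 14 5-{[(3S,4E,6R,7R)-3-[(tert-butyldimethylsilyl)oxy]-6-methyl-7-[(triethylsilyl)oxy]-9-(trimethylsilyl)non-4-en-8-yn-1-yl]sulfonyl}-1-phenyl-1H-tetrazole
Conditions: (NH4)6Mo7O24·4H2O (20 mol%), 30% H2O2, EtOH, 0 °C
Reagents that add atoms: hydrogen peroxide, OO
Why: Molybdate-catalysed peroxide oxidation of the tetrazolyl sulfide to the sulfone does not epoxidise the disubstituted alkene or touch the alkyne and silyl ethers at 0 °C.

Step 8
Reactants: 15 (S)-2-(but-3-en-1-yl)oxirane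
Product: 16 (4S)-oct-7-en-1-yn-4-ol
Conditions: LiC≡CH·H2NCH2CH2NH2, DMSO, 0 °C to rt
Reagents that add atoms: lithium acetylide–ethane-1,2-diamine complex, [Li+].[C-]#C.NCCN
Why: SN2 opening of the terminal epoxide at its CH2 carbon by acetylide leaves the C11 stereocentre (S) as bought.

Step 9
Reactants: 16 (4S)-oct-7-en-1-yn-4-ol
Product: 17 tert-butyldimethyl{[(4S)-oct-7-en-1-yn-4-yl]oxy}silane
Conditions: t-BuMe2SiCl, imidazole, DMF, rt
Reagents that add atoms: tert-butylchlorodimethylsilane, CC(C)(C)[Si](C)(C)Cl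
Why: Silyl ether formation protects the C11 hydroxyl so that the later C14 aldehyde cannot close to a lactol.

Step 10
Reactants: 17 tert-butyldimethyl{[(4S)-oct-7-en-1-yn-4-yl]oxy}silane
Product: 18 (4S)-4-[(tert-butyldimethylsilyl)oxy]hept-6-ynal
Conditions: OsO4 (2 mol%), NaIO4 (4 equiv), 2,6-lutidine, dioxane/H2O (3:1), rt
Reagents that add atoms: sodium periodate, [Na+].[O-]I(=O)(=O)=O
Why: Lemieux–Johnson oxidative cleavage takes the monosubstituted alkene to the C14 aldehyde because OsO4 reacts far faster with the alkene than with the terminal alkyne.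

Step 11
Reactants: 18 (4S)-4-[(tert-butyldimethylsilyl)oxy]hept-6-ynal; 19 4,4-diethoxybut-1-ene
Product: 20 (4S,8E)-4-[(tert-butyldimethylsilyl)oxy]-10,10-diethoxy-6-methylidenedec-8-enal
Conditions: [CpRu(MeCN)3]PF6 (10 mol%), acetone, rt
Reagents that add atoms: none
Why: Trost ruthenium-catalysed Alder-ene coupling joins the internal alkyne carbon to the alkene terminus with transfer of an allylic hydrogen, giving the branched 1,4-diene with the exo-methylene at C9 and an E C6=C7 alkene next to the acetal.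

Step 12
Reactants: 14 5-{[(3S,4E,6R,7R)-3-[(tert-butyldimethylsilyl)oxy]-6-methyl-7-[(triethylsilyl)oxy]-9-(trimethylsilyl)non-4-en-8-yn-1-yl]sulfonyl}-1-phenyl-1H-tetrazole; 20 (4S,8E)-4-[(tert-butyldimethylsilyl)oxy]-10,10-diethoxy-6-methylidenedec-8-enal
Product: 23 (2E,7S,10E,13S,14E,16R,17R)-7,13-bis[(tert-butyldimethylsilyl)oxy]-16-methyl-5-methylidene-17-[(triethylsilyl)oxy]nonadeca-2,10,14-trien-18-ynal, via silylalkyne acetal 21 (not isolated), via alkyne acetal 22 (not isolated)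
Conditions: KN(SiMe3)2, DME, −60 °C to rt; then MeOH, K2CO3, rt; then 5% aq. oxalic acid, THF, 0 °C
Reagents that add atoms: water, O
Why: Julia–Kocienski olefination in DME gives the E C14=C15 alkene (21), methanolic carbonate then cleaves the alkynyl C–Si bond (22), and the brief oxalic acid quench hydrolyses the very labile α,β-unsaturated acetal to the enal while all silyl ethers survive.

Step 13
Reactants: 24 2,2,6-trimethyl-4H-1,3-dioxin-4-one
Product: 26 [(2,2-dimethyl-6-methylidene-6H-1,3-dioxin-4-yl)oxy]trimethylsilane, via lithium dienolate 25 (not isolated)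
Conditions: LiN(iPr)2, THF, −78 °C; Me3SiCl
Reagents that add atoms: chlorotrimethylsilane, C[Si](C)(C)Cl
Why: γ-Deprotonation of the vinylogous ester gives dienolate 25, which is silylated on oxygen to the dienol ether used in the vinylogous Mukaiyama aldol.

Step 14
Reactants: 23 (2E,7S,10E,13S,14E,16R,17R)-7,13-bis[(tert-butyldimethylsilyl)oxy]-16-methyl-5-methylidene-17-[(triethylsilyl)oxy]nonadeca-2,10,14-trien-18-ynal; 26 [(2,2-dimethyl-6-methylidene-6H-1,3-dioxin-4-yl)oxy]trimethylsilane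
Product: 28 6-[(2S,3E,8S,11E,14S,15E,17R,18R)-8,14-bis[(tert-butyldimethylsilyl)oxy]-2-hydroxy-17-methyl-6-methylidene-18-[(triethylsilyl)oxy]icosa-3,11,15-trien-19-yn-1-yl]-2,2-dimethyl-4H-1,3-dioxin-4-one, via trimethylsilyl ether 27 (not isolated)
Conditions: Ti(OiPr)4 (20 mol%), (S)-BINOL (20 mol%), 4 Å MS, THF, −78 to 0 °C; then citric acid, MeOH, 0 °C
Reagents that add atoms: none
Why: Catalytic asymmetric vinylogous Mukaiyama aldol: the (S)-BINOL titanium Lewis acid directs the γ-carbon of 26 to the Si face of the enal (same facial sense as the Keck allylation), setting C5 (S) and installing C1–C4 as a masked β-keto acid, and mild acid removes the transferred trimethylsilyl group from 27.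

Step 15
Reactants: 28 6-[(2S,3E,8S,11E,14S,15E,17R,18R)-8,14-bis[(tert-butyldimethylsilyl)oxy]-2-hydroxy-17-methyl-6-methylidene-18-[(triethylsilyl)oxy]icosa-3,11,15-trien-19-yn-1-yl]-2,2-dimethyl-4H-1,3-dioxin-4-one
Product: 29 6-[(2S,3E,8S,11E,14S,15E,17R,18R)-2,8,14-tris[(tert-butyldimethylsilyl)oxy]-17-methyl-6-methylidene-18-[(triethylsilyl)oxy]icosa-3,11,15-trien-19-yn-1-yl]-2,2-dimethyl-4H-1,3-dioxin-4-one
Conditions: t-BuMe2SiCl, imidazole, DMAP (cat.), DMF, rt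
Reagents that add atoms: tert-butylchlorodimethylsilane, CC(C)(C)[Si](C)(C)Cl
Why: Silyl ether formation blocks the C5 hydroxyl, which would otherwise capture the acylketene as a six-membered lactone.

Step 16
Reactants: 29 6-[(2S,3E,8S,11E,14S,15E,17R,18R)-2,8,14-tris[(tert-butyldimethylsilyl)oxy]-17-methyl-6-methylidene-18-[(triethylsilyl)oxy]icosa-3,11,15-trien-19-yn-1-yl]-2,2-dimethyl-4H-1,3-dioxin-4-one
Product: 30 6-[(2S,3E,8S,11E,14S,15E,17R,18R)-2,8,14-tris[(tert-butyldimethylsilyl)oxy]-18-hydroxy-17-methyl-6-methylidene-icosa-3,11,15-trien-19-yn-1-yl]-2,2-dimethyl-4H-1,3-dioxin-4-one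
Conditions: PPTS (0.2 equiv), MeOH/CH2Cl2 (1:4), 0 °C
Reagents that add atoms: none
Why: Acid-catalysed methanolysis removes a triethylsilyl ether about a hundred times faster than secondary tert-butyldimethylsilyl ethers, freeing only the C21 hydroxyl.

Step 17
Reactants: 30 6-[(2S,3E,8S,11E,14S,15E,17R,18R)-2,8,14-tris[(tert-butyldimethylsilyl)oxy]-18-hydroxy-17-methyl-6-methylidene-icosa-3,11,15-trien-19-yn-1-yl]-2,2-dimethyl-4H-1,3-dioxin-4-one
Product: 32 (6S,7E,12S,15E,18S,19E,21R,22R)-6,12,18-tris[(tert-butyldimethylsilyl)oxy]-22-ethynyl-21-methyl-10-methylidene-1-oxacyclodocosa-7,15,19-triene-2,4-dione, via acylketene 31 (not isolated)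
Conditions: PhMe (0.5 mM, slow addition), 110 °C, 2 h
Reagents that add atoms: none
Why: Boeckman acylketene macrolactonisation: retro-hetero-Diels–Alder loss of acetone gives acylketene 31, and its only free hydroxyl (C21) adds intramolecularly under high dilution to close the 22-membered β-keto lactone without any acid activation or seco-acid handling.

Step 18
Reactants: 32 (6S,7E,12S,15E,18S,19E,21R,22R)-6,12,18-tris[(tert-butyldimethylsilyl)oxy]-22-ethynyl-21-methyl-10-methylidene-1-oxacyclodocosa-7,15,19-triene-2,4-dione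
Product: 33 (6S,7E,12S,15E,18S,19E,21R,22R)-22-ethynyl-6,12,18-trihydroxy-21-methyl-10-methylidene-1-oxacyclodocosa-7,15,19-triene-2,4-dione
Conditions: HF·pyridine, pyridine, THF, 0 °C to rt
Reagents that add atoms: none
Why: Buffered HF cleaves the three Si–O bonds without base, which the β-keto lactone (β-elimination, translactonisation) would not tolerate.

Step 19
Reactants: 33 (6S,7E,12S,15E,18S,19E,21R,22R)-22-ethynyl-6,12,18-trihydroxy-21-methyl-10-methylidene-1-oxacyclodocosa-7,15,19-triene-2,4-dione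
Product: 34 (4S,6S,7E,12S,15E,18S,19E,21R,22R)-22-ethynyl-4,6,12,18-tetrahydroxy-21-methyl-10-methylidene-1-oxacyclodocosa-7,15,19-trien-2-one
Conditions: Me4NBH(OAc)3, MeCN/AcOH (2:1), −30 °C
Reagents that add atoms: none
Why: Evans–Saksena reduction: the C5 hydroxyl binds boron and delivers hydride intramolecularly through a chair-like transition state to the C3 ketone, giving the 3,5-anti diol (C3 S) and leaving the lactone untouched.

Step 20
Reactants: 35 but-2-yn-1-ol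
Product: 37 (2Z)-3-iodobut-2-en-1-ol, via vinylalanate 36 (not isolated)
Conditions: NaAlH2(OCH2CH2OMe)2, THF, 0 °C to rt; then I2, −78 to 0 °C
Reagents that add atoms: iodine, II
Why: Alkoxide-directed trans-hydroalumination puts aluminium on C3 cis to the CH2O group (36), and iodinolysis with retention gives the Z-iodide that fixes the later C24=C25 geometry.

Step 21
Reactants: 37 (2Z)-3-iodobut-2-en-1-ol
Product: 38 (2Z)-3-iodobut-2-enal
Conditions: MnO2 (20 equiv), CH2Cl2, rt, dark, used at once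
Reagents that add atoms: none
Why: MnO2 oxidation of the allylic alcohol is neutral and does not isomerise the Z-iodoalkene.

Step 22
Reactants: 38 (2Z)-3-iodobut-2-enal; 39 (but-3-en-1-yl)triphenylphosphonium bromide
Product: 41 (2Z,4Z)-2-iodoocta-2,4,7-triene, via phosphorus ylide 40 (not isolated)
Conditions: NaN(SiMe3)2, THF, −78 °C; then 38, −78 to 0 °C, dark
Reagents that add atoms: none
Why: Wittig reaction of the non-stabilised ylide 40 under lithium-free conditions is Z-selective (kinetic cis-oxaphosphetane), creating the C26=C27 Z-alkene and the skipped terminal vinyl group.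

Step 23
Reactants: 34 (4S,6S,7E,12S,15E,18S,19E,21R,22R)-22-ethynyl-4,6,12,18-tetrahydroxy-21-methyl-10-methylidene-1-oxacyclodocosa-7,15,19-trien-2-one; 41 (2Z,4Z)-2-iodoocta-2,4,7-triene
Product: 43 (4S,6S,7E,12S,15E,18S,19E,21R,22S)-4,6,12,18-tetrahydroxy-21-methyl-22-[(1E,3Z,5Z)-3-methylnona-1,3,5,8-tetraen-1-yl]-10-methylidene-1-oxacyclodocosa-7,15,19-trien-2-one, via vinylstannane 42 (not isolated)
Conditions: Pd2(dba)3 (2.5 mol%), Cy3P·HBF4 (10 mol%), iPr2NEt (20 mol%), Bu3SnH (1.1 equiv), CH2Cl2, 0 °C; then 41, Cu(O2CC4H3S) (2 equiv), NMP, 0 °C to rt, dark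
Reagents that add atoms: none
Why: Palladium-catalysed syn hydrostannation gives E-vinylstannane 42 (tin on the distal carbon, favoured by the bulky phosphine and the branched propargylic centre), and the copper carboxylate then mediates a Stille-type (Liebeskind) coupling with 41 with retention of every alkene geometry, so the heat-sensitive triene appears only in the last step.

**Compound list**
1 | (S)-but-3-yn-2-ol | C[C@H](O)C#C | starting material
2 | (S)-but-3-yn-2-yl methanesulfonate | C[C@H](OS(C)(=O)=O)C#C | intermediate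
3 | 3-(trimethylsilyl)prop-2-ynal | C[Si](C)(C)C#CC=O | starting material
4 | ethyl[(M)-buta-1,2-dien-1-yl]zinc | [H]C(C)=[C@@]=C([H])[Zn]CC | intermediate
5 | (3R,4R)-4-methyl-1-(trimethylsilyl)hexa-1,5-diyn-3-ol | C#C[C@@H](C)[C@@H](O)C#C[Si](C)(C)C | intermediate
6 | triethyl{[(3R,4R)-4-methyl-1-(trimethylsilyl)hexa-1,5-diyn-3-yl]oxy}silane | C#C[C@@H](C)[C@@H](O[Si](CC)(CC)CC)C#C[Si](C)(C)C | intermediate
7 | prop-2-enal | C=CC=O | starting material
8 | 1-phenyl-1H-tetrazole-5-thiol | Sc1nnnn1-c1ccccc1 | starting material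
9 | 3-[(1-phenyl-1H-tetrazol-5-yl)sulfanyl]propanal | O=CCCSc1nnnn1-c1ccccc1 | intermediate
10 | dicyclohexyl[(1E,3R,4R)-3-methyl-4-[(triethylsilyl)oxy]-6-(trimethylsilyl)hex-1-en-5-yn-1-yl]borane | C1CCCCC1B(C1CCCCC1)/C=C/[C@@H](C)[C@@H](O[Si](CC)(CC)CC)C#C[Si](C)(C)C | intermediate
11 | methyl[(1E,3R,4R)-3-methyl-4-[(triethylsilyl)oxy]-6-(trimethylsilyl)hex-1-en-5-yn-1-yl]zinc | C[Zn]/C=C/[C@@H](C)[C@@H](O[Si](CC)(CC)CC)C#C[Si](C)(C)C | intermediate
12 | (3S,4E,6R,7R)-6-methyl-1-[(1-phenyl-1H-tetrazol-5-yl)sulfanyl]-7-[(triethylsilyl)oxy]-9-(trimethylsilyl)non-4-en-8-yn-3-ol | c1ccccc1-n1nnnc1SCC[C@H](O)/C=C/[C@@H](C)[C@@H](O[Si](CC)(CC)CC)C#C[Si](C)(C)C | intermediate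
13 | 5-{[(3S,4E,6R,7R)-3-[(tert-butyldimethylsilyl)oxy]-6-methyl-7-[(triethylsilyl)oxy]-9-(trimethylsilyl)non-4-en-8-yn-1-yl]sulfanyl}-1-phenyl-1H-tetrazole | c1ccccc1-n1nnnc1SCC[C@H](O[Si](C)(C)C(C)(C)C)/C=C/[C@@H](C)[C@@H](O[Si](CC)(CC)CC)C#C[Si](C)(C)C | intermediate
14 | 5-{[(3S,4E,6R,7R)-3-[(tert-butyldimethylsilyl)oxy]-6-methyl-7-[(triethylsilyl)oxy]-9-(trimethylsilyl)non-4-en-8-yn-1-yl]sulfonyl}-1-phenyl-1H-tetrazole | c1ccccc1-n1nnnc1S(=O)(=O)CC[C@H](O[Si](C)(C)C(C)(C)C)/C=C/[C@@H](C)[C@@H](O[Si](CC)(CC)CC)C#C[Si](C)(C)C | intermediate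
15 | (S)-2-(but-3-en-1-yl)oxirane | C=CCC[C@H]1CO1 | starting material
16 | (4S)-oct-7-en-1-yn-4-ol | C#CC[C@@H](O)CCC=C | intermediate
17 | tert-butyldimethyl{[(4S)-oct-7-en-1-yn-4-yl]oxy}silane | C#CC[C@@H](O[Si](C)(C)C(C)(C)C)CCC=C | intermediate
18 | (4S)-4-[(tert-butyldimethylsilyl)oxy]hept-6-ynal | C#CC[C@@H](O[Si](C)(C)C(C)(C)C)CCC=O | intermediate
19 | 4,4-diethoxybut-1-ene (but-3-enal diethyl acetal) | C=CCC(OCC)OCC | starting material
20 | (4S,8E)-4-[(tert-butyldimethylsilyl)oxy]-10,10-diethoxy-6-methylidenedec-8-enal | CCOC(OCC)/C=C/CC(=C)C[C@@H](O[Si](C)(C)C(C)(C)C)CCC=O | intermediate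
21 | (2E,7S,10E,13S,14E,16R,17R)-7,13-bis[(tert-butyldimethylsilyl)oxy]-1,1-diethoxy-16-methyl-5-methylidene-17-[(triethylsilyl)oxy]-19-(trimethylsilyl)nonadeca-2,10,14-trien-18-yne | CCOC(OCC)/C=C/CC(=C)C[C@@H](O[Si](C)(C)C(C)(C)C)CC/C=C/C[C@H](O[Si](C)(C)C(C)(C)C)/C=C/[C@@H](C)[C@@H](O[Si](CC)(CC)CC)C#C[Si](C)(C)C | intermediate
22 | (2E,7S,10E,13S,14E,16R,17R)-7,13-bis[(tert-butyldimethylsilyl)oxy]-1,1-diethoxy-16-methyl-5-methylidene-17-[(triethylsilyl)oxy]nonadeca-2,10,14-trien-18-yne | CCOC(OCC)/C=C/CC(=C)C[C@@H](O[Si](C)(C)C(C)(C)C)CC/C=C/C[C@H](O[Si](C)(C)C(C)(C)C)/C=C/[C@@H](C)[C@@H](O[Si](CC)(CC)CC)C#C | intermediate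
23 | (2E,7S,10E,13S,14E,16R,17R)-7,13-bis[(tert-butyldimethylsilyl)oxy]-16-methyl-5-methylidene-17-[(triethylsilyl)oxy]nonadeca-2,10,14-trien-18-ynal | O=C/C=C/CC(=C)C[C@@H](O[Si](C)(C)C(C)(C)C)CC/C=C/C[C@H](O[Si](C)(C)C(C)(C)C)/C=C/[C@@H](C)[C@@H](O[Si](CC)(CC)CC)C#C | intermediate
24 | 2,2,6-trimethyl-4H-1,3-dioxin-4-one | CC1=CC(=O)OC(C)(C)O1 | starting material
25 | lithium 2,2-dimethyl-6-methylidene-6H-1,3-dioxin-4-olate | [Li+].[O-]C1=CC(=C)OC(C)(C)O1 | intermediate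
26 | [(2,2-dimethyl-6-methylidene-6H-1,3-dioxin-4-yl)oxy]trimethylsilane | C=C1C=C(O[Si](C)(C)C)OC(C)(C)O1 | intermediate
27 | 6-[(2S,3E,8S,11E,14S,15E,17R,18R)-8,14-bis[(tert-butyldimethylsilyl)oxy]-17-methyl-6-methylidene-18-[(triethylsilyl)oxy]-2-[(trimethylsilyl)oxy]icosa-3,11,15-trien-19-yn-1-yl]-2,2-dimethyl-4H-1,3-dioxin-4-one | CC1(C)OC(=O)C=C(O1)C[C@H](O[Si](C)(C)C)/C=C/CC(=C)C[C@@H](O[Si](C)(C)C(C)(C)C)CC/C=C/C[C@H](O[Si](C)(C)C(C)(C)C)/C=C/[C@@H](C)[C@@H](O[Si](CC)(CC)CC)C#C | intermediate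
28 | 6-[(2S,3E,8S,11E,14S,15E,17R,18R)-8,14-bis[(tert-butyldimethylsilyl)oxy]-2-hydroxy-17-methyl-6-methylidene-18-[(triethylsilyl)oxy]icosa-3,11,15-trien-19-yn-1-yl]-2,2-dimethyl-4H-1,3-dioxin-4-one | CC1(C)OC(=O)C=C(O1)C[C@H](O)/C=C/CC(=C)C[C@@H](O[Si](C)(C)C(C)(C)C)CC/C=C/C[C@H](O[Si](C)(C)C(C)(C)C)/C=C/[C@@H](C)[C@@H](O[Si](CC)(CC)CC)C#C | intermediate
29 | 6-[(2S,3E,8S,11E,14S,15E,17R,18R)-2,8,14-tris[(tert-butyldimethylsilyl)oxy]-17-methyl-6-methylidene-18-[(triethylsilyl)oxy]icosa-3,11,15-trien-19-yn-1-yl]-2,2-dimethyl-4H-1,3-dioxin-4-one | CC1(C)OC(=O)C=C(O1)C[C@H](O[Si](C)(C)C(C)(C)C)/C=C/CC(=C)C[C@@H](O[Si](C)(C)C(C)(C)C)CC/C=C/C[C@H](O[Si](C)(C)C(C)(C)C)/C=C/[C@@H](C)[C@@H](O[Si](CC)(CC)CC)C#C | intermediate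
30 | 6-[(2S,3E,8S,11E,14S,15E,17R,18R)-2,8,14-tris[(tert-butyldimethylsilyl)oxy]-18-hydroxy-17-methyl-6-methylidene-icosa-3,11,15-trien-19-yn-1-yl]-2,2-dimethyl-4H-1,3-dioxin-4-one | CC1(C)OC(=O)C=C(O1)C[C@H](O[Si](C)(C)C(C)(C)C)/C=C/CC(=C)C[C@@H](O[Si](C)(C)C(C)(C)C)CC/C=C/C[C@H](O[Si](C)(C)C(C)(C)C)/C=C/[C@@H](C)[C@@H](O)C#C | intermediate
31 | (5S,6E,11S,14E,17S,18E,20R,21R)-5,11,17-tris[(tert-butyldimethylsilyl)oxy]-21-hydroxy-20-methyl-9-methylidene-3-oxotricosa-1,6,14,18-tetraen-22-yn-1-one (acylketene) | O=C=CC(=O)C[C@H](O[Si](C)(C)C(C)(C)C)/C=C/CC(=C)C[C@@H](O[Si](C)(C)C(C)(C)C)CC/C=C/C[C@H](O[Si](C)(C)C(C)(C)C)/C=C/[C@@H](C)[C@@H](O)C#C | intermediate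
32 | (6S,7E,12S,15E,18S,19E,21R,22R)-6,12,18-tris[(tert-butyldimethylsilyl)oxy]-22-ethynyl-21-methyl-10-methylidene-1-oxacyclodocosa-7,15,19-triene-2,4-dione | C#C[C@@H]1OC(=O)CC(=O)C[C@H](O[Si](C)(C)C(C)(C)C)/C=C/CC(=C)C[C@@H](O[Si](C)(C)C(C)(C)C)CC/C=C/C[C@H](O[Si](C)(C)C(C)(C)C)/C=C/[C@H]1C | intermediate
33 | (6S,7E,12S,15E,18S,19E,21R,22R)-22-ethynyl-6,12,18-trihydroxy-21-methyl-10-methylidene-1-oxacyclodocosa-7,15,19-triene-2,4-dione | C#C[C@@H]1OC(=O)CC(=O)C[C@H](O)/C=C/CC(=C)C[C@@H](O)CC/C=C/C[C@H](O)/C=C/[C@H]1C | intermediate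
34 | (4S,6S,7E,12S,15E,18S,19E,21R,22R)-22-ethynyl-4,6,12,18-tetrahydroxy-21-methyl-10-methylidene-1-oxacyclodocosa-7,15,19-trien-2-one | C#C[C@@H]1OC(=O)C[C@@H](O)C[C@H](O)/C=C/CC(=C)C[C@@H](O)CC/C=C/C[C@H](O)/C=C/[C@H]1C | intermediate
35 | but-2-yn-1-ol | CC#CCO | starting material
36 | sodium 2,2-bis(2-methoxyethoxy)-3-methyl-2,5-dihydro-1,2-oxaluminol-2-uide | CC1=CCO[Al-]1(OCCOC)OCCOC.[Na+] | intermediate
37 | (2Z)-3-iodobut-2-en-1-ol | C/C(I)=C/CO | intermediate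
38 | (2Z)-3-iodobut-2-enal | C/C(I)=C/C=O | intermediate
39 | (but-3-en-1-yl)triphenylphosphonium bromide | C=CCC[P+](c1ccccc1)(c1ccccc1)c1ccccc1.[Br-] | starting material
40 | (but-3-en-1-ylidene)triphenyl-λ5-phosphane | C=CCC=P(c1ccccc1)(c1ccccc1)c1ccccc1 | intermediate
41 | (2Z,4Z)-2-iodoocta-2,4,7-triene | C/C(I)=C/C=C\CC=C | intermediate
42 | (4S,6S,7E,12S,15E,18S,19E,21R,22R)-4,6,12,18-tetrahydroxy-21-methyl-10-methylidene-22-[(E)-2-(tributylstannyl)ethenyl]-1-oxacyclodocosa-7,15,19-trien-2-one | CCCC[Sn](CCCC)(CCCC)/C=C/[C@@H]1OC(=O)C[C@@H](O)C[C@H](O)/C=C/CC(=C)C[C@@H](O)CC/C=C/C[C@H](O)/C=C/[C@H]1C | intermediate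
43 | (4S,6S,7E,12S,15E,18S,19E,21R,22S)-4,6,12,18-tetrahydroxy-21-methyl-22-[(1E,3Z,5Z)-3-methylnona-1,3,5,8-tetraen-1-yl]-10-methylidene-1-oxacyclodocosa-7,15,19-trien-2-one | C=CC\C=C/C=C(C)\C=C\[C@@H]1OC(=O)C[C@@H](O)C[C@H](O)/C=C/CC(=C)C[C@@H](O)CC/C=C/C[C@H](O)/C=C/[C@H]1C | target

**Step count**
Total: 23 steps. Longest linear sequence: 14 steps (1, 2, 3, 5, 6, 7, 12, 14, 15, 16, 17, 18, 19, 23).

**Steps most likely to fail, with fallbacks**

Step 17 (acylketene macrolactonisation). The risks are oligomerisation and β-elimination of the C5 silyloxy group at 110 °C. The fallback sets out from 29. Heating 29 with 2-methylpropane-2-thiol in toluene at 110 °C captures the acylketene intermolecularly as S-tert-butyl (5S,6E,11S,14E,17S,18E,20R,21R)-5,11,17-tris[(tert-butyldimethylsilyl)oxy]-20-methyl-9-methylidene-3-oxo-21-[(triethylsilyl)oxy]tricosa-6,14,18-trien-22-ynethioate F1. PPTS in MeOH then removes the C21 triethylsilyl group to give the 21-hydroxy thioester F2. The ring is closed at room temperature by AgO2CCF3-promoted thioester activation under high dilution, which comes back to the route at 32.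

Step 5 (alkenylzinc addition). The risks are loss of the thiolate from aldehyde 9 by β-elimination and weak control at C17 if the tetrazole binds zinc. The fallback sets out from 6 and 9. The terminal alkyne of 6 is lithiated (n-BuLi, THF, −78 °C) and added to 9 to give (6R,7R)-6-methyl-1-[(1-phenyl-1H-tetrazol-5-yl)sulfanyl]-7-[(triethylsilyl)oxy]-9-(trimethylsilyl)nona-4,8-diyn-3-ol F3 as a C3 epimer mixture. Dess–Martin periodinane oxidises it to the corresponding nona-4,8-diyn-3-one F4. Noyori transfer hydrogenation with RuCl(p-cymene)[(S,S)-TsDPEN] in iPrOH sets the carbinol, giving the (3S,6R,7R)-nona-4,8-diyn-3-ol F5. NaAlH2(OCH2CH2OMe)2 then reduces only the hydroxyl-bearing alkyne to the E-alkene, which comes back to the route at 12.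

Step 23 (hydrostannation and coupling on the unprotected macrolide). The risks are the proximal stannane regioisomer, protodestannylation and erosion of the Z,Z geometry. The fallback sets out from 34. Hydroboration of the terminal alkyne with pinacolborane (Cp2Zr(H)Cl cat., Et3N, CH2Cl2; excess reagent, O–B esters cleaved on work-up) gives (4S,6S,7E,12S,15E,18S,19E,21R,22S)-4,6,12,18-tetrahydroxy-21-methyl-10-methylidene-22-[(E)-2-(4,4,5,5-tetramethyl-1,3,2-dioxaborolan-2-yl)ethenyl]-1-oxacyclodocosa-7,15,19-trien-2-one F6. Suzuki–Miyaura coupling of F6 with 41 (Pd(PPh3)4, aqueous K3PO4, THF, rt, dark) arrives directly at 43.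

Further compounds
F1 | step 17 | S-tert-butyl (5S,6E,11S,14E,17S,18E,20R,21R)-5,11,17-tris[(tert-butyldimethylsilyl)oxy]-20-methyl-9-methylidene-3-oxo-21-[(triethylsilyl)oxy]tricosa-6,14,18-trien-22-ynethioate | CC(C)(C)SC(=O)CC(=O)C[C@H](O[Si](C)(C)C(C)(C)C)/C=C/CC(=C)C[C@@H](O[Si](C)(C)C(C)(C)C)CC/C=C/C[C@H](O[Si](C)(C)C(C)(C)C)/C=C/[C@@H](C)[C@@H](O[Si](CC)(CC)CC)C#C
F2 | step 17 | S-tert-butyl (5S,6E,11S,14E,17S,18E,20R,21R)-5,11,17-tris[(tert-butyldimethylsilyl)oxy]-21-hydroxy-20-methyl-9-methylidene-3-oxotricosa-6,14,18-trien-22-ynethioate | CC(C)(C)SC(=O)CC(=O)C[C@H](O[Si](C)(C)C(C)(C)C)/C=C/CC(=C)C[C@@H](O[Si](C)(C)C(C)(C)C)CC/C=C/C[C@H](O[Si](C)(C)C(C)(C)C)/C=C/[C@@H](C)[C@@H](O)C#C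
F3 | step 5 | (6R,7R)-6-methyl-1-[(1-phenyl-1H-tetrazol-5-yl)sulfanyl]-7-[(triethylsilyl)oxy]-9-(trimethylsilyl)nona-4,8-diyn-3-ol (C3 epimer mixture) | OC(CCSc1nnnn1-c1ccccc1)C#C[C@@H](C)[C@@H](O[Si](CC)(CC)CC)C#C[Si](C)(C)C
F4 | step 5 | (6R,7R)-6-methyl-1-[(1-phenyl-1H-tetrazol-5-yl)sulfanyl]-7-[(triethylsilyl)oxy]-9-(trimethylsilyl)nona-4,8-diyn-3-one | O=C(CCSc1nnnn1-c1ccccc1)C#C[C@@H](C)[C@@H](O[Si](CC)(CC)CC)C#C[Si](C)(C)C
F5 | step 5 | (3S,6R,7R)-6-methyl-1-[(1-phenyl-1H-tetrazol-5-yl)sulfanyl]-7-[(triethylsilyl)oxy]-9-(trimethylsilyl)nona-4,8-diyn-3-ol | c1ccccc1-n1nnnc1SCC[C@H](O)C#C[C@@H](C)[C@@H](O[Si](CC)(CC)CC)C#C[Si](C)(C)C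
F6 | step 23 | (4S,6S,7E,12S,15E,18S,19E,21R,22S)-4,6,12,18-tetrahydroxy-21-methyl-10-methylidene-22-[(E)-2-(4,4,5,5-tetramethyl-1,3,2-dioxaborolan-2-yl)ethenyl]-1-oxacyclodocosa-7,15,19-trien-2-one | CC1(C)OB(OC1(C)C)/C=C/[C@@H]1OC(=O)C[C@@H](O)C[C@H](O)/C=C/CC(=C)C[C@@H](O)CC/C=C/C[C@H](O)/C=C/[C@H]1C
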